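Two questions stand on each of two flasks: which species holds most of the charged substrate at the end, and how much.

| flask | substrate | remark | time |
|---|---|---|---|
| Wednesday's | 0.15 M | run made earlier |  |
| Friday's | 0.23 M | run made earlier |  |
| north-west | 0.31 M |  | 6.0 min |
| south | 0.31 M |  | 10 min |

| run | time / min | substrate / % | isomer of the product A / % | intermediate / % | target / % |
|---|---|---|---|---|---|
| Wednesday's | 0.250 | 96.6 | 3.0 | 3.3 | 0.5 |
| Wednesday's | 0.667 | 89.0 | 2.2 | 8.9 | 2.1 |
| Wednesday's | 1.33 | 79.7 | 3.5 | 14.7 | 4.1 |
| Wednesday's | 2.00 | 70.1 | 2.6 | 18.1 | 6.3 |
| Wednesday's | 3.00 | 58.8 | 8.6 | 22.0 | 8.6 |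
| Wednesday's | 4.00 | 47.8 | 12.6 | 20.7 | 10.3 |
| Wednesday's | 5.00 | 43.6 | 17.9 | 25.0 | 12.7 |
| Friday's | 0.250 | 96.5 | 0.1 | 2.8 | 0 |
| Friday's | 0.667 | 88.3 | 0 | 8.7 | 1.4 |
| Friday's | 1.33 | 79.4 | 2.7 | 15.2 | 3.8 |
| Friday's | 2.00 | 71.8 | 2.5 | 18.0 | 4.7 |
| Friday's | 3.00 | 60.1 | 7.9 | 21.7 | 7.7 |
| Friday's | 4.00 | 50.2 | 12.6 | 24.4 | 10.0 |
| Friday's | 5.00 | 42.0 | 19.7 | 25.4 | 11.2 |

(each reading ± 1 percentage point)

* which of these there is most of at the end, counted by the substrate in it, north-west (isomer of the product A / intermediate / substrate / target)
* which of these there is most of at the end, counted by the substrate in it, south (isomer of the product A / intermediate / substrate / target)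
* how much there is at the end of the one of these that leads, in percent of the substrate charged: north-west
* how much there is at the end of the one of these that leads, in percent of the substrate charged: south

- steps that have been proposed: intermediate <-> isomer of the product A; target <-> isomer of the product B; intermediate <-> target; substrate -> intermediate
- a reading of target is of its free form alone

I fold this into one number. The last substrate readings of Wednesday's and Friday's runs differ by 1.6 percentage points despite different charges, so I leave the charge out and take from the pair a first-order rate constant of 0.170 min⁻¹. What is neither substrate nor isomer of the product A I call the held share, a quasi-steady pool. It reads 38.4% at 5.00 min and 38.4% at 4.00 min. If it stays, substrate and isomer of the product A draw level when substrate stands at 30.8%.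

The lead number, rate constant times time divided by the same product at that crossing, says which of these two leads while the held share stays: below one substrate, above one isomer of the product A. North-west has 0.865, with substrate at 36.1%. South has 1.44, with isomer of the product A at 43.3%. But the number compares two species, so I check one more: intermediate last read 25.4% on Friday, less than my figure for north-west's substrate.

The forecast, not quite my figures, gives substrate at 35% in north-west and isomer of the product A at 44% in south, holding that “the rate shows no concentration dependence”.

North-west gives substrate at 35.2%, south isomer of the product A at 43.4%, under this scheme: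

    intermediate ⇌ isomer of the product A (K = 12.0, k = 0.00370 s⁻¹)
    target ⇌ isomer of the product B (K = 0.240, k = 0.00630 s⁻¹)
    intermediate ⇌ target (K = 0.520, k = 0.0110 s⁻¹)
    substrate → intermediate (k = 0.00290 s⁻¹)

The held share stands at 40.8% in north-west and 39.0% in south, and the lead numbers 0.865 and 1.44 name the leaders. North-west read at 15 min has lead number 2.16, above one, and isomer of the product A leads at 61.7%, with the held share down to 30.9%. In north-west, the step from intermediate into target reaches the midpoint of its turnover up to 6.0 min at 2.17 min, sooner than the step into isomer of the product A at 3.65 min. In south, target stands at 11.9% at 5.00 min and 12.5% at 10.0 min, while isomer of the product A climbs from 18.8% to 43.4%.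

Readings and results come from a simulation from invented constants; noise was put on by code.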